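**Retrosynthetic overview**
- Target ⇒ tetralin phenol: the C8–OOH group is installed last by para-selective singlet-oxygen dearomatization of aromatic ring C.
- Phenol ⇒ angular-vinyl cross-conjugated dienone: a dienone–phenol rearrangement (cationic 1,2-vinyl shift, C8 → C14) puts the vinyl group into the crowded position and aromatizes ring C.
- Dienone ⇒ bicyclic enone (dehydrogenation) ⇒ 2-ethylidene ketone + 3-methylbut-3-en-2-one (deconjugative Robinson annulation builds ring C onto ring B).
- Ethylidene ketone ⇒ ring B keto ester + acetaldehyde; keto ester ⇒ 2-methylcyclohex-2-enone + isopropenyl Grignard + methyl acrylate (one enantioselective conjugate addition/Michael trapping sets C5 and C10).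
- Ring order: ring B is purchased, ring C is annulated second, then aromatized by the shift and dearomatized again by O2.

Assumption: carbons carry cleistanthane labels (C5 isopropenyl-bearing, C10 quaternary methyl-bearing, C8 the OOH carbon, C9 ring-fusion sp2 carbon, C12 carbonyl, C13 methyl-bearing, C14 vinyl-bearing), and the ligand enantiomer in step 1 is the one that gives 5R.

**Step 1**
Reactants: 1 2-methylcyclohex-2-en-1-one; 2 isopropenylmagnesium bromide; 3 methyl acrylate
Product: 5 methyl 3-[(1R,6R)-1-methyl-2-oxo-6-(prop-1-en-2-yl)cyclohexyl]propanoate, via bromomagnesium enolate 4 (not isolated)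
Conditions: Cu(OTf)2 (4 mol %), 3-(1-hydroxy-4-methylpentan-2-yl)-1-mesityl-4,5-dihydroimidazolium hexafluorophosphate (chiral NHC precursor, 6 mol %, one antipode), Et2O, −30 °C, slow addition of 2; then 3, DMPU, −40 → 0 °C
Reagents that add atoms: isopropenylmagnesium bromide (2) CC(=C)[Mg]Br; methyl acrylate (3) C=CC(=O)OC
Why: Proposed new method: the chiral NHC complex of monovalent copper (formed in situ) converts the Grignard reagent into an alkenylcuprate that adds 1,4 through a π-complex and a trivalent-copper σ-adduct, the ligand choosing the enone face and fixing C5 as R, and the regiodefined magnesium enolate 4 then adds to methyl acrylate anti to the pseudoaxial isopropenyl group, setting C10 (methyl cis and propanoate arm trans to isopropenyl); the closest known reaction type is the Cu–NHC-catalysed asymmetric conjugate addition of alkyl Grignard reagents to 2-methylcyclohexenone with alkyl-halide trapping of the enolate.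

**Step 2**
Reactants: 5 methyl 3-[(1R,6R)-1-methyl-2-oxo-6-(prop-1-en-2-yl)cyclohexyl]propanoate; 6 acetaldehyde
Product: 9 methyl 3-[(1R,3E,6R)-3-ethylidene-1-methyl-2-oxo-6-(prop-1-en-2-yl)cyclohexyl]propanoate, via lithium aldolate 7 (not isolated), via aldol mesylate 8 (not isolated)
Conditions: LiN(i-Pr)2, THF, −78 °C; CH3CHO; then MsCl, −78 → 0 °C; then DBU, rt
Reagents that add atoms: acetaldehyde (6) CC=O
Why: Aldol condensation: only C8 carries enolizable ketone α-hydrogens (C10 is quaternary), so the lithium enolate adds to acetaldehyde and DBU eliminates the in situ mesylate (E1cB) to the more stable (E)-enone, with C5 and C10 untouched.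

**Step 3**
Reactants: 9 methyl 3-[(1R,3E,6R)-3-ethylidene-1-methyl-2-oxo-6-(prop-1-en-2-yl)cyclohexyl]propanoate; 10 3-methylbut-3-en-2-one
Product: 12 methyl 3-[(1R,2R)-4a-ethenyl-1,6-dimethyl-7-oxo-2-(prop-1-en-2-yl)-1,2,3,4,4a,5,6,7-octahydronaphthalen-1-yl]propanoate (epimer mixture at C8 and C13), via diketone Michael adduct 11 (not isolated)
Conditions: KOt-Bu (0.2 equiv), PhMe/t-BuOH, 0 °C; then pyrrolidine (0.3 equiv), AcOH (0.3 equiv), 80 °C
Reagents that add atoms: 3-methylbut-3-en-2-one (10) CC(=C)C(C)=O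
Why: Deconjugative Robinson annulation: γ-deprotonation gives the extended dienolate (the other α-carbon, C10, is blocked), which reacts at its α-carbon C8 with the enone to create the vinyl-bearing quaternary carbon, and enamine-mediated intramolecular aldol condensation of the methyl ketone onto C9 closes ring C without hydroxide that would saponify the ester; the new centres at C8 and C13 are erased later, so their configuration is irrelevant.

**Step 4**
Reactants: 12 methyl 3-[(1R,2R)-4a-ethenyl-1,6-dimethyl-7-oxo-2-(prop-1-en-2-yl)-1,2,3,4,4a,5,6,7-octahydronaphthalen-1-yl]propanoate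
Product: 13 methyl 3-[(1R,2R)-4a-ethenyl-1,6-dimethyl-7-oxo-2-(prop-1-en-2-yl)-1,2,3,4,4a,7-hexahydronaphthalen-1-yl]propanoate
Conditions: IBX (2.0 equiv), 4-methoxypyridine N-oxide (2.0 equiv), DMSO, 25 °C
Reagents that add atoms: none
Why: IBX α,β-dehydrogenation of the enone can only introduce the C13=C14 double bond because both γ-carbons (C8 and C10) are quaternary, giving the cross-conjugated dienone at room temperature without touching the isolated alkenes, the ester, or C5 and C10.

**Step 5**
Reactants: 13 methyl 3-[(1R,2R)-4a-ethenyl-1,6-dimethyl-7-oxo-2-(prop-1-en-2-yl)-1,2,3,4,4a,7-hexahydronaphthalen-1-yl]propanoate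
Product: 15 methyl 3-[(1R,2R)-5-ethenyl-7-hydroxy-1,6-dimethyl-2-(prop-1-en-2-yl)-1,2,3,4-tetrahydronaphthalen-1-yl]propanoate, via aryl trifluoroacetate 14 (not isolated)
Conditions: (CF3CO)2O, 2,6-di-tert-butyl-4-methylpyridine, CH2Cl2, 0 °C → rt; then MeOH, rt
Reagents that add atoms: none
Why: Dienone–phenol rearrangement: O-trifluoroacetylation gives an acyloxy-pentadienyl cation in which the vinyl group (a far better migrating group than the ring CH2, whose shift to C14 would need an impossible meta-bridged ring) undergoes a 1,2-shift from C8 to the unsubstituted terminus C14, loss of H14 aromatizes ring C, the hindered base protects the isopropenyl group from acid, and methanol cleaves the aryl ester; C8 becomes sp2 and C5 and C10 are not involved.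

**Step 6**
Reactants: 15 methyl 3-[(1R,2R)-5-ethenyl-7-hydroxy-1,6-dimethyl-2-(prop-1-en-2-yl)-1,2,3,4-tetrahydronaphthalen-1-yl]propanoate
Product: 16 trigonochinene C, methyl 3-[(1R,2R,4aR)-5-ethenyl-4a-hydroperoxy-1,6-dimethyl-7-oxo-2-(prop-1-en-2-yl)-1,2,3,4,4a,7-hexahydronaphthalen-1-yl]propanoate
Conditions: O2 (1 atm), 5,10,15,20-tetraphenylporphyrin (1 mol %), white LEDs, CH2Cl2/MeOH 9:1, −20 °C
Reagents that add atoms: dioxygen O=O
Why: Singlet-oxygen oxidative dearomatization of a para-alkylphenol to a p-peroxyquinol: the electron-rich para carbon C8 reacts much faster than the 1,1-disubstituted alkene (ene reaction) or the styrene, and attack on the ring face anti to the larger C10 propanoate arm (syn to the C10 methyl) sets C8 as R.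

**Compound list**
1 | 2-methylcyclohex-2-en-1-one | CC1=CCCCC1=O | starting material
2 | isopropenylmagnesium bromide (prop-1-en-2-ylmagnesium bromide) | CC(=C)[Mg]Br | starting material
3 | methyl acrylate | C=CC(=O)OC | starting material
4 | bromomagnesium (3R)-2-methyl-3-(prop-1-en-2-yl)cyclohex-1-en-1-olate (not isolated) | CC(=C)[C@H]1CCCC(O[Mg]Br)=C1C | intermediate
5 | methyl 3-[(1R,6R)-1-methyl-2-oxo-6-(prop-1-en-2-yl)cyclohexyl]propanoate (methyl cis, propanoate arm trans to isopropenyl) | O=C1CCC[C@H](C(C)=C)[C@@]1(C)CCC(=O)OC | intermediate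
6 | acetaldehyde | CC=O | starting material
7 | lithium alkoxide of methyl 3-[(1R,6R)-3-(1-hydroxyethyl)-1-methyl-2-oxo-6-(prop-1-en-2-yl)cyclohexyl]propanoate (diastereomer mixture at the two new carbons; not isolated) | [Li+].CC([O-])C1CC[C@H](C(C)=C)[C@@](C)(CCC(=O)OC)C1=O | intermediate
8 | methyl 3-[(1R,6R)-1-methyl-3-[1-(methylsulfonyloxy)ethyl]-2-oxo-6-(prop-1-en-2-yl)cyclohexyl]propanoate (diastereomer mixture; not isolated) | CC(OS(C)(=O)=O)C1CC[C@H](C(C)=C)[C@@](C)(CCC(=O)OC)C1=O | intermediate
9 | methyl 3-[(1R,3E,6R)-3-ethylidene-1-methyl-2-oxo-6-(prop-1-en-2-yl)cyclohexyl]propanoate | C/C=C1\CC[C@H](C(C)=C)[C@@](C)(CCC(=O)OC)C1=O | intermediate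
10 | 3-methylbut-3-en-2-one | CC(=C)C(C)=O | starting material
11 | methyl 3-[(1R,6R)-3-ethenyl-1-methyl-3-(2-methyl-3-oxobutyl)-2-oxo-6-(prop-1-en-2-yl)cyclohexyl]propanoate (epimer mixture at C8 and C13; not isolated) | C=CC1(CC(C)C(C)=O)CC[C@H](C(C)=C)[C@@](C)(CCC(=O)OC)C1=O | intermediate
12 | methyl 3-[(1R,2R)-4a-ethenyl-1,6-dimethyl-7-oxo-2-(prop-1-en-2-yl)-1,2,3,4,4a,5,6,7-octahydronaphthalen-1-yl]propanoate (epimer mixture at C4a and C6) | C=CC12CC[C@H](C(C)=C)[C@@](C)(CCC(=O)OC)C1=CC(=O)C(C)C2 | intermediate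
13 | methyl 3-[(1R,2R)-4a-ethenyl-1,6-dimethyl-7-oxo-2-(prop-1-en-2-yl)-1,2,3,4,4a,7-hexahydronaphthalen-1-yl]propanoate (either C4a epimer) | C=CC12CC[C@H](C(C)=C)[C@@](C)(CCC(=O)OC)C1=CC(=O)C(C)=C2 | intermediate
14 | methyl 3-[(1R,2R)-5-ethenyl-1,6-dimethyl-2-(prop-1-en-2-yl)-7-(trifluoroacetoxy)-1,2,3,4-tetrahydronaphthalen-1-yl]propanoate (not isolated) | C=Cc1c(C)c(OC(=O)C(F)(F)F)cc2c1CC[C@H](C(C)=C)[C@@]2(C)CCC(=O)OC | intermediate
15 | methyl 3-[(1R,2R)-5-ethenyl-7-hydroxy-1,6-dimethyl-2-(prop-1-en-2-yl)-1,2,3,4-tetrahydronaphthalen-1-yl]propanoate | C=Cc1c(C)c(O)cc2c1CC[C@H](C(C)=C)[C@@]2(C)CCC(=O)OC | intermediate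
16 | trigonochinene C, methyl 3-[(1R,2R,4aR)-5-ethenyl-4a-hydroperoxy-1,6-dimethyl-7-oxo-2-(prop-1-en-2-yl)-1,2,3,4,4a,7-hexahydronaphthalen-1-yl]propanoate | C=CC1=C(C)C(=O)C=C2[C@]1(OO)CC[C@H](C(=C)C)[C@@]2(C)CCC(=O)OC | target

**Summary**
Total step count: 6. Longest linear sequence: 6 steps (1 → 16); no protecting groups.

**Three steps most likely to fail**

Step 1 (the proposed new method). Neither high enantioselectivity with an alkenyl Grignard reagent nor clean Michael trapping of the magnesium enolate by acrylate has been shown. The fallback uses known chemistry only, sets out from 1 and comes back at 5. Achiral copper-catalysed conjugate addition of 2 to 1 (CuBr·SMe2, 5 mol %, Me3SiCl, THF, −78 °C) gives the racemic silyl enol ether trimethyl{[2-methyl-3-(prop-1-en-2-yl)cyclohex-1-en-1-yl]oxy}silane F1. MeLi (THF, 0 °C) cleaves it to the regiodefined racemic lithium 2-methyl-3-(prop-1-en-2-yl)cyclohex-1-en-1-olate F2, which adds to 3 at −78 °C anti to the isopropenyl group. This gives the racemic trans keto ester, that is 5 together with its mirror image methyl 3-[(1S,6S)-1-methyl-2-oxo-6-(prop-1-en-2-yl)cyclohexyl]propanoate F3. Preparative chromatography on a chiral stationary phase removes F3 and returns 5.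

Step 3. The α-branched enone 10 is a sluggish, reversible Michael acceptor. The dienolate may therefore drift to γ-attack, and the aldol closure onto a ketone flanked by two quaternary carbons is slow. The fallback changes the building block and the bond order; it sets out from 9 and comes back at 12. The same two-stage annulation is run with the unbranched, far more electrophilic but-3-en-2-one. It passes through the diketone methyl 3-[(1R,6R)-3-ethenyl-1-methyl-2-oxo-3-(3-oxobutyl)-6-(prop-1-en-2-yl)cyclohexyl]propanoate F4 to the nor-methyl enone methyl 3-[(1R,2R)-4a-ethenyl-1-methyl-7-oxo-2-(prop-1-en-2-yl)-1,2,3,4,4a,5,6,7-octahydronaphthalen-1-yl]propanoate F5. The C13 methyl group is then introduced by kinetic α′-deprotonation (LiN(i-Pr)2, 1.0 equiv, THF, −78 °C) and MeI, giving 12.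

Step 6. The facial selectivity at C8 rests only on substrate bias (propanoate arm versus methyl at C10) and may be modest. The fallback replaces reliance on selectivity by a separate-and-recycle loop; it sets out from 15 and comes back at 16. The photooxygenation mixture is separated by HPLC into 16 and the unwanted epimer methyl 3-[(1R,2R,4aS)-5-ethenyl-4a-hydroperoxy-1,6-dimethyl-7-oxo-2-(prop-1-en-2-yl)-1,2,3,4,4a,7-hexahydronaphthalen-1-yl]propanoate F6. Zn dust in AcOH reduces F6 through the p-quinol methyl 3-[(1R,2R,4aS)-5-ethenyl-4a-hydroxy-1,6-dimethyl-7-oxo-2-(prop-1-en-2-yl)-1,2,3,4,4a,7-hexahydronaphthalen-1-yl]propanoate F7 back to phenol 15 (reductive re-aromatization). Phenol 15 is oxidized again under the step 6 conditions to 16.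

**Further compounds**
F1 | step 1 | racemic trimethyl{[2-methyl-3-(prop-1-en-2-yl)cyclohex-1-en-1-yl]oxy}silane | CC(=C)C1CCCC(O[Si](C)(C)C)=C1C
F2 | step 1 | racemic lithium 2-methyl-3-(prop-1-en-2-yl)cyclohex-1-en-1-olate | [Li+].CC(=C)C1CCCC([O-])=C1C
F3 | step 1 | methyl 3-[(1S,6S)-1-methyl-2-oxo-6-(prop-1-en-2-yl)cyclohexyl]propanoate (enantiomer of 5) | O=C1CCC[C@@H](C(C)=C)[C@]1(C)CCC(=O)OC
F4 | step 3 | methyl 3-[(1R,6R)-3-ethenyl-1-methyl-2-oxo-3-(3-oxobutyl)-6-(prop-1-en-2-yl)cyclohexyl]propanoate | C=CC1(CCC(C)=O)CC[C@H](C(C)=C)[C@@](C)(CCC(=O)OC)C1=O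
F5 | step 3 | methyl 3-[(1R,2R)-4a-ethenyl-1-methyl-7-oxo-2-(prop-1-en-2-yl)-1,2,3,4,4a,5,6,7-octahydronaphthalen-1-yl]propanoate | C=CC12CC[C@H](C(C)=C)[C@@](C)(CCC(=O)OC)C1=CC(=O)CC2
F6 | step 6 | methyl 3-[(1R,2R,4aS)-5-ethenyl-4a-hydroperoxy-1,6-dimethyl-7-oxo-2-(prop-1-en-2-yl)-1,2,3,4,4a,7-hexahydronaphthalen-1-yl]propanoate | C=CC1=C(C)C(=O)C=C2[C@@]1(OO)CC[C@H](C(=C)C)[C@@]2(C)CCC(=O)OC
F7 | step 6 | methyl 3-[(1R,2R,4aS)-5-ethenyl-4a-hydroxy-1,6-dimethyl-7-oxo-2-(prop-1-en-2-yl)-1,2,3,4,4a,7-hexahydronaphthalen-1-yl]propanoate | C=CC1=C(C)C(=O)C=C2[C@@]1(O)CC[C@H](C(=C)C)[C@@]2(C)CCC(=O)OC
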